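S = 8.76: that is the selectivity factor, the trapping rate of intermediate A over its leak to intermediate B at the charged [capture agent].

| flask | substrate | capture agent | time | remark |
|---|---|---|---|---|
| west | 0.37 M | 0.370 M | 20 h | a closed flask charged with all of it at once and left for 20 h |
| north-east | 0.37 M | 0.370 M |  | a single well-mixed tank run continuously and read at steady state, 20 h in it on average |
| north | 0.37 M (fed, over 16.0 h) | 0.370 M | 20 h | all but substrate at the start; substrate goes in evenly over 16.0 h, the run ends at 20 h |
| south-east | 0.37 M | 0.370 M | 20 h | a tube with plug flow, the mixed feed as stated, residence time 20 h |

    substrate → intermediate A (k1 = 0.021 min⁻¹)
    intermediate B → intermediate C (k2 = 0.015 min⁻¹)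
    intermediate A + capture agent → trapped intermediate (k3 = 0.018 M⁻¹ min⁻¹)
    intermediate C → product (k4 = 0.0088 min⁻¹)
    intermediate A → intermediate B (k5 = 7.6 × 10⁻⁴ min⁻¹)

- the set-up with the highest amount of intermediate A at the outlet or at the end, in percent of the substrate put in ("none" if the first two lie within 2 percentage points) (west / north-east / north / south-east / none)
- amount of intermediate A at the outlet or at the end, in percent of the substrate put in, west
- amount of intermediate A at the outlet or at the end, in percent of the substrate put in, north-east
- amount of intermediate A at the outlet or at the end, in percent of the substrate put in, north
- amount of intermediate A at the outlet or at the end, in percent of the substrate put in, south-east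

- the stated concentrations are those of everything mixed, before any reaction; amounts are the same in each set-up
- the feed brings no volume worth counting
- run time (west): 20 h

Draw west, the closed flask. The start belongs to substrate: its half-life of 0.55 h is shorter than the 1.7 h of trapping at charged concentrations, so [intermediate A] climbs steeply and its knee comes early. Now divide the two losses of intermediate A: [intermediate A] and time cancel. Let f be the share of capture agent left. Then f = exp(−S × leaked/charged capture agent), where leaked counts intermediate B, intermediate C and product.

Find the level. In west the two charges are equal, so at the level, where trapped and leaked together make up the charge, the leaked share equals f, and f = exp(−Sf). Newton from a rough start gives 18.1%, then 18.9%.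

Look for the crossing. Trapping equals leak at f = 1/S = 11.4%, which lies below the level, so in west trapping stays ahead. Near the level, intermediate A has a half-life of 5.71 h, short against 20 h. Holding the leak at its final value from the start, the rate law integrates to 2.21% at the end of west. Read that as low, since it charges the leak too early. A parcel in the south-east tube runs the same course. My reckoning stops there, without north or the tank.

The forecast names north-east, with 3.3% for west, 18.9% for north-east, 13.7% for north and 3.3% for south-east; its west figure is higher than my 2.21%. One of its grounds: “the closed flask and the plug-flow tube behave identically”.

The simulation gives north-east as best, with 18.9%, then north with 14.6%, and west and south-east with 3.18% and 3.18%. West holds 19.0% of its capture agent at 200 h. Put the rule to work on north, whose charges are also equal: its leaked share at 20.0 h is 14.2%, which gives f = 28.8%; north holds 28.8% of its capture agent.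

Take the neighbour of north charged with 1.5 M of substrate. Its leaked amount of 0.406 M gives f = 0.00669%, below the crossing. That flask holds 0.00669% of its capture agent and 48.2% of its substrate as intermediate A.

The constants come from no measurement; the run is a simulation.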